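## Retrosynthetic overview

1. The target comes from global MOM removal. Before that, the C8–CH2 bond is made by a nickel-catalysed radical cross-electrophile coupling. The partners are the complete (2S)-8-iodoflavanone and an unprotected, enantiopure C5 iodohydrin, whose carbinol centre comes from a hydrolytic kinetic resolution and lies β to the radical carbon.
2. The C2–aryl bond and the 2S centre come from a rhodium-catalysed asymmetric 1,4-addition of a catechol-derived boronic acid to an 8-iodochromone.
3. Ring C comes from a mirror-symmetric 2,6-diiodophenol and 3-ethoxyacryloyl chloride by O-acylation, I–Mg exchange, O→C acyl shift and addition–elimination. The unused iodine is the later coupling handle.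
4. Ring A comes from resorcinol: bis-MOM ether, lithiation/prenylation between the two oxygens, iridium C–H borylation/oxidation for the third oxygen, then double iodination.
5. Ring order: rings A and B are bought as benzene rings (resorcinol, catechol). Ring C is the only ring formed (step 5), and its C2=C3 bond is saturated in step 8.

Assumption: the SMILES is read as 2S at the flavanone carbon and 2R in the side chain, and all five numbered starting materials, including (E)-3-ethoxyacryloyl chloride, are taken as catalogue items (MOM = CH2OCH3, prenyl = 3-methylbut-2-en-1-yl).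

## Route

Step 1
Reactants: 1 resorcinol (benzene-1,3-diol)
Product: 2 1,3-bis(methoxymethoxy)benzene
Conditions: MOMCl (2.4 equiv), iPr2NEt (3 equiv), CH2Cl2, 0 °C to rt
Reagents that add atoms: chloromethyl methyl ether (MOMCl), COCCl
Why: Williamson-type O-alkylation caps both phenols as acetal ethers that direct the lithiation of step 2, survive bases, organometallics and low-valent metals, and all leave together in the last step.

Step 2
Reactants: 2 1,3-bis(methoxymethoxy)benzene; 3 prenyl bromide (1-bromo-3-methylbut-2-ene)
Product: 5 1,3-bis(methoxymethoxy)-2-(3-methylbut-2-en-1-yl)benzene, via aryllithium 4 (not isolated)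
Conditions: n-BuLi (1.1 equiv), THF, 0 °C to rt, 1 h; then 3 (1.2 equiv), −78 °C to rt
Reagents that add atoms: n-butyllithium, [Li]CCCC (lithium of 4 only)
Why: In this directed ortho-metalation the C–H between the two chelating OMOM groups is by far the most acidic, and the aryllithium displaces bromide at the primary allylic carbon (SN2), which places the future C6 prenyl group.

Step 3
Reactants: 5 1,3-bis(methoxymethoxy)-2-(3-methylbut-2-en-1-yl)benzene
Product: 7 3,5-bis(methoxymethoxy)-4-(3-methylbut-2-en-1-yl)phenol, via pinacol boronate 6 (not isolated)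
Conditions: [Ir(OMe)(cod)]2 (1.5 mol %), 4,4'-di-tert-butyl-2,2'-bipyridine (3 mol %), B2pin2 (1.0 equiv), THF, 60 °C; then 30 % H2O2, aq NaOH (1 equiv), 0 °C
Reagents that add atoms: hydrogen peroxide, OO (phenol oxygen of 7); bis(pinacolato)diboron, CC1(C)OB(OC1(C)C)B1OC(C)(C)C(C)(C)O1 (Bpin of 6 only)
Why: Sterically controlled iridium-catalysed aromatic C–H borylation reaches only the one C–H without an ortho substituent (para to prenyl), the trisubstituted alkene is too hindered for hydroboration by HBpin, and boronate oxidation (1,2-aryl shift from boron to oxygen) gives the phenol that becomes O1.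

Step 4
Reactants: 7 3,5-bis(methoxymethoxy)-4-(3-methylbut-2-en-1-yl)phenol
Product: 8 2,6-diiodo-3,5-bis(methoxymethoxy)-4-(3-methylbut-2-en-1-yl)phenol
Conditions: I2 (2.05 equiv), NaHCO3 (2.5 equiv), THF/H2O 1:1, 0 °C, dark
Reagents that add atoms: iodine, [I][I]
Why: Electrophilic aromatic iodination of this very electron-rich phenoxide outruns attack of iodine on the alkene, the two free positions are equivalent so taking both removes any mono/di selectivity issue, and iodocyclisation of the prenyl group is blocked because both neighbouring oxygens carry MOM.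

Step 5
Reactants: 8 2,6-diiodo-3,5-bis(methoxymethoxy)-4-(3-methylbut-2-en-1-yl)phenol; 9 (E)-3-ethoxyacryloyl chloride
Product: 14 8-iodo-5,7-bis(methoxymethoxy)-6-(3-methylbut-2-en-1-yl)-4H-chromen-4-one, via sodium phenoxide 10 (not isolated), via aryl ethoxyacrylate 11 (not isolated), via arylmagnesium chloride 12 (not isolated), via magnesium phenoxide enone 13 (not isolated)
Conditions: NaH (1.05 equiv), THF, 0 °C; 9 (1.0 equiv), 0 °C to rt; then iPrMgCl·LiCl (1.1 equiv), −60 °C to rt; aq NH4Cl, then PPTS (cat.), CH2Cl2, rt if EtOH loss is incomplete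
Reagents that add atoms: sodium hydride, [Na+].[H-] (sodium of 10 only); isopropylmagnesium chloride, CC(C)[Mg]Cl (MgCl of 12 and 13 only)
Why: Proposed new method: after O-acylation, fast I–Mg exchange at one of two equivalent C–I bonds puts a carbanion next to the aryl ester, a 1,3 O→C acyl shift (closest known type: the anionic Fries rearrangement triggered by metal–halogen exchange on ortho-halophenyl esters) gives phenoxide 13, and its 6-endo oxa-Michael addition with loss of ethoxide (as in the enaminone route to chromones) closes ring C, while the symmetry of 8 makes the result regiochemically unambiguous and leaves the second iodine at C8.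

Step 6
Reactants: 15 catechol (benzene-1,2-diol)
Product: 16 1,2-bis(methoxymethoxy)benzene
Conditions: MOMCl (2.4 equiv), iPr2NEt (3 equiv), CH2Cl2, 0 °C to rt
Reagents that add atoms: chloromethyl methyl ether (MOMCl), COCCl
Why: Williamson-type O-alkylation masks the oxidation-prone catechol with the same group used on ring A, so that one final operation frees all phenols.

Step 7
Reactants: 16 1,2-bis(methoxymethoxy)benzene
Product: 18 [3,4-bis(methoxymethoxy)phenyl]boronic acid, via pinacol boronate 17 (not isolated)
Conditions: [Ir(OMe)(cod)]2 (1 mol %), 4,4'-di-tert-butyl-2,2'-bipyridine (2 mol %), B2pin2 (1.0 equiv), THF, 80 °C; then NaIO4 (3 equiv), NH4OAc (3 equiv), acetone/H2O, rt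
Reagents that add atoms: bis(pinacolato)diboron, CC1(C)OB(OC1(C)C)B1OC(C)(C)C(C)(C)O1 (boron); water, O (the two OH groups on boron)
Why: Iridium-catalysed C–H borylation of a 1,2-disubstituted benzene goes to C4, the only kind of C–H without an ortho substituent, and periodate destroys the liberated pinacol so that the ester hydrolyses to the free acid in a near-neutral buffer that MOM ethers tolerate.

Step 8
Reactants: 14 8-iodo-5,7-bis(methoxymethoxy)-6-(3-methylbut-2-en-1-yl)-4H-chromen-4-one; 18 [3,4-bis(methoxymethoxy)phenyl]boronic acid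
Product: 19 (2S)-2-[3,4-bis(methoxymethoxy)phenyl]-8-iodo-5,7-bis(methoxymethoxy)-6-(3-methylbut-2-en-1-yl)chroman-4-one
Conditions: [Rh(OH)(cod)]2 (2.5 mol %), (S)-MeO-F12-BIPHEP [(S)-2,2'-bis{bis(3,4,5-trifluorophenyl)phosphino}-6,6'-dimethoxybiphenyl] (5.5 mol %), 18 (2.5 equiv), CH2Cl2/H2O 10:1, 20 °C
Reagents that add atoms: none
Why: In this Hayashi–Miyaura asymmetric 1,4-addition the aryl–rhodium species bearing the (S)-biaryl diphosphine inserts C2=C3 on the face that gives (S)-3-arylcyclohexanones from cyclohexenone, which maps onto 2S here (checked by CD on the first run), fast hydrolysis of the oxa-π-allyl rhodium prevents ring opening, and the electron-poor monovalent rhodium does not insert into the hindered C–I bond at 20 °C.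

Step 9
Reactants: 20 methacrolein (2-methylprop-2-enal)
Product: 21 rac-2-(prop-1-en-2-yl)oxirane
Conditions: Me3SI (1.1 equiv), NaH (1.1 equiv), DMSO/THF, 0 °C to rt; distil
Reagents that add atoms: trimethylsulfonium iodide, C[S+](C)C.[I-] (epoxide CH2)
Why: In this Corey–Chaykovsky epoxidation the unstabilised sulfonium ylide adds 1,2 to the enal and the betaine closes to the racemic vinyl epoxide.

Step 10
Reactants: 21 rac-2-(prop-1-en-2-yl)oxirane
Product: 22 (2S)-3-methylbut-3-ene-1,2-diol
Conditions: (R,R)-(salen)Co(OAc) [salen = N,N'-bis(3,5-di-tert-butylsalicylidene)cyclohexane-1,2-diamine dianion] (1 mol %), H2O (0.40 equiv), neat, 0 °C to rt; pump off unreacted epoxide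
Reagents that add atoms: water, O
Why: In this Jacobsen hydrolytic kinetic resolution the (R,R)-catalyst delivers water to the CH2 terminus of the (S)-epoxide only (the sense known for alkyl- and vinyl-oxiranes), so the C–O bond at the stereocentre is retained and the (S)-diol forms, with sub-stoichiometric water keeping its ee high.

Step 11
Reactants: 22 (2S)-3-methylbut-3-ene-1,2-diol
Product: 23 (2S)-1-iodo-3-methylbut-3-en-2-ol
Conditions: PPh3 (1.05 equiv), I2 (1.05 equiv), imidazole (1.1 equiv), CH2Cl2, 0 °C, dark; use promptly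
Reagents that add atoms: iodine, [I][I]
Why: Appel-type (Garegg–Samuelsson) iodination with one equivalent of reagent at 0 °C is selective for the primary alcohol, fixes iodine unambiguously at C1 (direct iodide opening of the vinyl epoxide would also hit the allylic carbon), and leaves the stereocentre untouched.

Step 12 (key step)
Reactants: 19 (2S)-2-[3,4-bis(methoxymethoxy)phenyl]-8-iodo-5,7-bis(methoxymethoxy)-6-(3-methylbut-2-en-1-yl)chroman-4-one; 23 (2S)-1-iodo-3-methylbut-3-en-2-ol
Product: 25 (2S)-2-[3,4-bis(methoxymethoxy)phenyl]-8-[(2R)-2-hydroxy-3-methylbut-3-en-1-yl]-5,7-bis(methoxymethoxy)-6-(3-methylbut-2-en-1-yl)chroman-4-one, via primary alkyl radical 24 (not isolated)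
Conditions: NiCl2(dme) (15 mol %), 4,4'-di-tert-butyl-2,2'-bipyridine (18 mol %), Mn powder (3 equiv), NaI (0.25 equiv), DMPU, 30 °C; 23 (2.5 equiv) added over 6 h
Reagents that add atoms: none
Why: In this nickel-catalysed reductive cross-electrophile coupling (radical chain) zerovalent nickel inserts into the aryl C–I bond of 19, monovalent nickel abstracts iodine from 23 to give radical 24, and trapping by the aryl-nickel species followed by reductive elimination forms C8–CH2 without base or carbanion (no epoxide closure, no SN2' path, no enolisation or ring opening at C2), free iodohydrins being the competent intermediates of the known aryl halide/epoxide version, while the carbinol carbon is β to the radical centre and keeps its configuration (S becomes R only through CIP priorities).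

Step 13
Reactants: 25 tetra-MOM ether of the target
Product: 26 (2S)-2-(3,4-dihydroxyphenyl)-5,7-dihydroxy-8-[(2R)-2-hydroxy-3-methylbut-3-en-1-yl]-6-(3-methylbut-2-en-1-yl)chroman-4-one
Conditions: HCl (1.25 M in MeOH), 35–40 °C, 3–5 h; NaHCO3 quench to pH 6, no basic work-up
Reagents that add atoms: none
Why: Acid-catalysed acetal exchange with methanol removes the four phenolic MOM groups as dimethoxymethane under conditions routinely used for prenylated flavanones, which are too mild to protonate the alkenes, ionise the unactivated secondary allylic alcohol or open ring C, so both stereocentres persist.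

## Compound list

1 | resorcinol | Oc1cccc(O)c1 | starting material
2 | 1,3-bis(methoxymethoxy)benzene | COCOc1cccc(OCOC)c1 | intermediate
3 | prenyl bromide | CC(C)=CCBr | starting material
4 | 2-lithio-1,3-bis(methoxymethoxy)benzene | [Li]c1c(OCOC)cccc1OCOC | intermediate (not isolated)
5 | 1,3-bis(methoxymethoxy)-2-(3-methylbut-2-en-1-yl)benzene | CC(C)=CCc1c(OCOC)cccc1OCOC | intermediate
6 | 2-[3,5-bis(methoxymethoxy)-4-(3-methylbut-2-en-1-yl)phenyl]-4,4,5,5-tetramethyl-1,3,2-dioxaborolane | CC(C)=CCc1c(OCOC)cc(B2OC(C)(C)C(C)(C)O2)cc1OCOC | intermediate (not isolated)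
7 | 3,5-bis(methoxymethoxy)-4-(3-methylbut-2-en-1-yl)phenol | CC(C)=CCc1c(OCOC)cc(O)cc1OCOC | intermediate
8 | 2,6-diiodo-3,5-bis(methoxymethoxy)-4-(3-methylbut-2-en-1-yl)phenol | Ic1c(OCOC)c(CC=C(C)C)c(OCOC)c(c1O)I | intermediate
9 | (E)-3-ethoxyacryloyl chloride | CCO/C=C/C(=O)Cl | starting material
10 | sodium phenoxide of 8 | Ic1c(OCOC)c(CC=C(C)C)c(OCOC)c(c1[O-])I.[Na+] | intermediate (not isolated)
11 | 2,6-diiodo-3,5-bis(methoxymethoxy)-4-(3-methylbut-2-en-1-yl)phenyl (E)-3-ethoxyacrylate | Ic1c(OCOC)c(CC=C(C)C)c(OCOC)c(c1OC(=O)/C=C/OCC)I | intermediate (not isolated)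
12 | arylmagnesium chloride from 11 (one iodine exchanged) | Ic1c(OCOC)c(CC=C(C)C)c(OCOC)c(c1OC(=O)/C=C/OCC)[Mg]Cl | intermediate (not isolated)
13 | chloromagnesium phenoxide of (E)-3-ethoxy-1-[2-hydroxy-3-iodo-4,6-bis(methoxymethoxy)-5-(3-methylbut-2-en-1-yl)phenyl]prop-2-en-1-one | Ic1c(OCOC)c(CC=C(C)C)c(OCOC)c(c1O[Mg]Cl)C(=O)/C=C/OCC | intermediate (not isolated)
14 | 8-iodo-5,7-bis(methoxymethoxy)-6-(3-methylbut-2-en-1-yl)-4H-chromen-4-one | Ic1c(OCOC)c(CC=C(C)C)c(OCOC)c2c1occc2=O | intermediate
15 | catechol | Oc1ccccc1O | starting material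
16 | 1,2-bis(methoxymethoxy)benzene | COCOc1ccccc1OCOC | intermediate
17 | 2-[3,4-bis(methoxymethoxy)phenyl]-4,4,5,5-tetramethyl-1,3,2-dioxaborolane | COCOc1ccc(B2OC(C)(C)C(C)(C)O2)cc1OCOC | intermediate (not isolated)
18 | [3,4-bis(methoxymethoxy)phenyl]boronic acid | COCOc1ccc(B(O)O)cc1OCOC | intermediate
19 | (2S)-2-[3,4-bis(methoxymethoxy)phenyl]-8-iodo-5,7-bis(methoxymethoxy)-6-(3-methylbut-2-en-1-yl)chroman-4-one | Ic1c(OCOC)c(CC=C(C)C)c(OCOC)c2c1O[C@H](c1ccc(OCOC)c(OCOC)c1)CC2=O | intermediate
20 | methacrolein | C=C(C)C=O | starting material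
21 | rac-2-(prop-1-en-2-yl)oxirane | C=C(C)C1CO1 | intermediate
22 | (2S)-3-methylbut-3-ene-1,2-diol | C=C(C)[C@H](O)CO | intermediate
23 | (2S)-1-iodo-3-methylbut-3-en-2-ol | C=C(C)[C@H](O)CI | intermediate
24 | 2-hydroxy-3-methylbut-3-en-1-yl radical (carbinol configuration as in 23) | C=C(C)[C@H](O)[CH2] | intermediate (not isolated)
25 | (2S)-2-[3,4-bis(methoxymethoxy)phenyl]-8-[(2R)-2-hydroxy-3-methylbut-3-en-1-yl]-5,7-bis(methoxymethoxy)-6-(3-methylbut-2-en-1-yl)chroman-4-one | C=C(C)[C@H](O)Cc1c(OCOC)c(CC=C(C)C)c(OCOC)c2c1O[C@H](c1ccc(OCOC)c(OCOC)c1)CC2=O | intermediate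
26 | (2S)-2-(3,4-dihydroxyphenyl)-5,7-dihydroxy-8-[(2R)-2-hydroxy-3-methylbut-3-en-1-yl]-6-(3-methylbut-2-en-1-yl)chroman-4-one | C=C(C)[C@H](O)Cc1c(O)c(CC=C(C)C)c(O)c2c1O[C@H](c1ccc(O)c(O)c1)CC2=O | target

## Step count and risks

Total step count: 13.
Longest linear sequence: 8 steps (1, 2, 3, 4, 5, 8, 12, 13).

**Step 12 (radical coupling).**
- Risks:
  - The aryl iodide has oxygen on both ortho positions, so hydrodeiodination may win.
  - The free iodohydrin may be lost as epoxide or isoprene.
  - Homoallyl radical 24 may undergo a 1,2-vinyl shift if trapping by nickel is slow.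
- Fallback: it sets out from 19 and 23 and comes back at 26.
  - The two roles are separated instead of reducing both halides in one pot.
  - 19 is inserted with Zn dust/LiCl (THF, 40 °C) to give the arylzinc iodide F1.
  - 23 is silylated (TBSOTf, 2,6-lutidine, CH2Cl2, −78 °C) to the silyl ether iodide F2.
  - CoCl2·2LiCl (20 mol %) with TMEDA in THF at 0 °C to rt joins them. This is a Negishi-type coupling in which cobalt abstracts iodine from F2 and the resulting primary radical is trapped at the aryl-metal, giving the silyl-protected coupling product F3.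
  - The methanolic HCl of step 13 then removes the TBS and the four MOM groups together to give 26.

**Step 5 (one-flask acylation, acyl shift and ring closure).**
- Risks:
  - The arylmagnesium may be too sluggish for the four-centre acyl shift.
  - It may transfer acyl between molecules.
  - The Grignard reagent may attack the activated ester.
- Fallback: it sets out from 8 and comes back at 14.
  - The acyl group is brought in intermolecularly and ring C is built from C2 + C1.
  - 8 is deprotonated with MeMgCl/LiCl and one iodine is exchanged with iPrMgCl·LiCl (THF, −20 °C) to give the magnesiated magnesium phenoxide F4.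
  - F4 is acylated with N-methoxy-N-methylacetamide to the hydroxyacetophenone F5.
  - Me2NCH(OMe)2 (toluene, 80 °C) gives the enaminone F6.
  - Warm AcOH (50 °C) closes F6 with loss of dimethylamine to 14.

**Step 8 (asymmetric arylation beside a C–I bond).**
- Risks:
  - The electron-rich, fully substituted chromone may add slowly.
  - Rhodium may be consumed by the aryl iodide.
- Fallback: it sets out from 14 (with 23 and 18) and comes back at 25.
  - The order of the two C–C bond formations is inverted.
  - The nickel/Mn coupling of step 12 is run on chromone 14 with 23 to give the side-chain chromone F7. F7 carries no halogen and no stereocentre at risk.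
  - The rhodium-catalysed 1,4-addition of 18 is then done on F7 under the step 8 conditions. Aryl-rhodium ignores the isolated alkenes and the free alcohol, and 25 is obtained directly.

## Further compounds

F1 | step 12 | arylzinc iodide from 19 | I[Zn]c1c(OCOC)c(CC=C(C)C)c(OCOC)c2c1O[C@H](c1ccc(OCOC)c(OCOC)c1)CC2=O
F2 | step 12 | tert-butyl{[(2S)-1-iodo-3-methylbut-3-en-2-yl]oxy}dimethylsilane | C=C(C)[C@H](O[Si](C)(C)C(C)(C)C)CI
F3 | step 12 | O-TBS ether of 25 | C=C(C)[C@H](O[Si](C)(C)C(C)(C)C)Cc1c(OCOC)c(CC=C(C)C)c(OCOC)c2c1O[C@H](c1ccc(OCOC)c(OCOC)c1)CC2=O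
F4 | step 5 | chloromagnesium 2-(chloromagnesio)-6-iodo-3,5-bis(methoxymethoxy)-4-(3-methylbut-2-en-1-yl)phenoxide | Cl[Mg]Oc1c([Mg]Cl)c(OCOC)c(CC=C(C)C)c(OCOC)c1I
F5 | step 5 | 1-[2-hydroxy-3-iodo-4,6-bis(methoxymethoxy)-5-(3-methylbut-2-en-1-yl)phenyl]ethanone | CC(=O)c1c(OCOC)c(CC=C(C)C)c(OCOC)c(c1O)I
F6 | step 5 | (E)-3-(dimethylamino)-1-[2-hydroxy-3-iodo-4,6-bis(methoxymethoxy)-5-(3-methylbut-2-en-1-yl)phenyl]prop-2-en-1-one | CN(C)/C=C/C(=O)c1c(OCOC)c(CC=C(C)C)c(OCOC)c(c1O)I
F7 | step 8 | 8-[(2R)-2-hydroxy-3-methylbut-3-en-1-yl]-5,7-bis(methoxymethoxy)-6-(3-methylbut-2-en-1-yl)-4H-chromen-4-one | C=C(C)[C@H](O)Cc1c(OCOC)c(CC=C(C)C)c(OCOC)c2c1occc2=O
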